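I start from the leftover: the free monomer still standing at the end, since the monomer in chains, crystals counted, is the charge minus that leftover.

common to all: free monomer 5.0 mM; initiator 26 µM; time 80 s

| charge | remark | temperature |
|---|---|---|
| theta | at 35 °C until 25 s, from then on at 85 °C |  |
| gamma |  | 60 °C |
| alpha |  | 85 °C |
| epsilon |  | 35 °C |

    initiator → 2 initiating radical (k1 = 0.00456 s⁻¹, Ea1 = 84.0 kJ mol⁻¹)
    free monomer + initiating radical → growing radical + monomer in chains (k2 = 6.41 × 10⁷ L mol⁻¹ s⁻¹, Ea2 = 17.0 kJ mol⁻¹)
    free monomer + growing radical → monomer in chains + growing radical, rate k3*[growing radical]*[free monomer] (k3 = 4.69 × 10⁵ L mol⁻¹ s⁻¹, Ea3 = 22.0 kJ mol⁻¹)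
    2 growing radical → dead chain (k4 = 5.4 × 10⁸ L mol⁻¹ s⁻¹, Ea4 = 13.0 kJ mol⁻¹)
    crystals ⇌ monomer in chains, rate k5*(cs5 - [monomer in chains]) while solid is left; crystals form when [monomer in chains] > cs5 (cs5 = 1.9 mM, k5 = 0.571 s⁻¹)
    (constants at 35 °C)

- amounts and yields of monomer in chains count crystals too
- a step written with two of one species runs at k times the square of its concentration and takes two of it each time
- given per volume of solution although it is solid: crystals
- at 35 °C the constants are as listed, elsewhere as the activation energies make them

* the flask that comes out highest in amount of monomer in chains, in percent of the free monomer charged, or "all alike" when all lie within 1.5 percentage points (theta / gamma / alpha / epsilon / all alike)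
* monomer in chains at the end, in percent of the free monomer charged, theta
* monomer in chains at the end, in percent of the free monomer charged, gamma
* monomer in chains at the end, in percent of the free monomer charged, alpha
* monomer in chains at the end, in percent of the free monomer charged, epsilon

The growth step is pseudo-first-order in free monomer, with k·c(growing radical) as its rate constant, so the leftover is the charge times the exponential of −X, where X is the time integral of that rate constant. Crystals take no part in that step and are counted in the yield, so I drop them.

Next I need c(growing radical). An initiating radical becomes a growing radical in about 3.12 × 10⁻⁶ s. At the start of epsilon the level at which making and losing of growing radical balance is 1.48 × 10⁻⁵ mM, and at that level the first half-life of c(growing radical) by termination is 0.0625 s, which is far shorter than the run, so in epsilon I take the two as balanced. c(growing radical) is then the square root of the decay constant times c(initiator) over the termination constant.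

Holding that start level through the run gives epsilon X = 0.556, and the same reckoning gives alpha X = 12.8, a leftover of <0.001%. That is the weak link. In alpha the initiator's decay constant is 0.443 s⁻¹, so it lives 2.26 s, far shorter than the run, and the radical curve falls away from its start.

So I replace the curve by its mean. The radical level falls as the exponential of −kt/2, and its mean is the start level times u/(kt/2), where u is one minus that exponential. Then X = reach × u. The reach, 3.05 at 35 °C, is the exponent a charge buys when burnt out at one temperature: 2 times the growth constant times the square root of the charge over the product of decay and termination constants. Its net energy is −26.5 kJ mol⁻¹, so heat shrinks it, to 1.40 in gamma and 0.719 in alpha, while u grows.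

Epsilon has u = 0.167, so X = 0.508 and the yield is 39.8%. Gamma, with decay constant 0.0534 s⁻¹, has u = 0.882, so X = 1.24 and the yield is 71.0%. Alpha uses nearly all of its reach, giving 51.3%. Theta spends its cold part at the cold reach, then carries the remaining initiator into the hot reach, so X = 0.848 and the yield is 57.2%. I commit to gamma as highest. Initiating radicals also take free monomer, at most 1.04% of the charge, so my figures may sit slightly low.

The forecast names gamma, with 71.4% there, 57.9% for theta, 52% for alpha and 40.1% for epsilon. Of alpha it says “initiator is exhausted early, so dead-end”. Its values stand above mine, and it adds 0.3 to 0.65 % for initiation.

The simulation gives gamma highest, with 71.5%, then theta 58.0%, alpha 52.1% and epsilon 40.1%.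

Theta's leftover of 42% reads as an exponent of 0.868, beside my 0.848. With the temperatures and times held, the reach goes with the square root of the charge, so a neighbour of theta charged with 0.044 mM of initiator has X = 1.10 and a reckoned yield of 66.7%. That neighbour gives 67.9%, with 32.1% of the free monomer left at 80.0 s.

The numbers were set for the occasion; the result is computed.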